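The cyclohexene ring is opened at C1–C6 and C2–C3. The retron is the C4=C5 alkene flanked by the cis-disposed allylic C3–O and C6–O bonds, next to the cis C1–O/C2–O pair. One catalytic enantioselective Diels–Alder reaction joins (1E,3E)-1-benzoyloxy-4-(triethylsilyloxy)butadiene (C3 to C6) to (Z)-2-acetoxy-3-benzoyloxyacrolein (C7, C1, C2). It closes the carbocycle and sets all four contiguous stereocentres, the fully substituted C1 included, with both benzoates already in place. The precursors are two flat, achiral, acyclic enol esters. The endo formyl group becomes C7. On its reduction the C1 acetate shifts to the primary oxygen and frees the tertiary alcohol.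

Key step: step 6

Numbering used throughout: C1 is the carbinol carbon, C2 and C3 are the benzoate carbons, C4=C5 is the alkene, C6 is the ring acetate carbon, and C7 is the exocyclic CH2.
Assumption: the sense of induction in step 6 is taken from the accepted pre-transition-state model of this catalyst family for 2-substituted acroleins. Both antipodes of the catalyst precursor are commercial.
Assumption: 1,3-dihydroxyacetone is bought as its dimer, which reverts to monomer 5 in pyridine.

Step 1
Reactants: 1 (Z)-but-2-ene-1,4-diol
Product: 2 (2Z)-4-hydroxybut-2-en-1-yl benzoate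
Conditions: BzCl (1 equiv), 1 (3 equiv), Et3N, CH2Cl2, 0 °C
Reagents that add atoms: benzoyl chloride, O=C(Cl)c1ccccc1
Why: This is a statistical O-acylation (nucleophilic acyl substitution) in which the excess of the symmetric diol should suppress the dibenzoate, and the Z alkene is not touched.

Step 2
Reactants: 2 (2Z)-4-hydroxybut-2-en-1-yl benzoate
Product: 3 (2Z)-4-oxobut-2-en-1-yl benzoate
Conditions: Dess–Martin periodinane, CH2Cl2, 0 °C; cold NaHCO3/Na2S2O3 wash, used without chromatography
Reagents that add atoms: none
Why: The Dess–Martin oxidation of an allylic primary alcohol runs cold and close to neutral, so the Z geometry needed in step 3 should be kept and the benzoate is inert.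

Step 3
Reactants: 3 (2Z)-4-oxobut-2-en-1-yl benzoate
Product: 4 (1E,3E)-4-[(triethylsilyl)oxy]buta-1,3-dien-1-yl benzoate
Conditions: Et3SiOTf, then Et3N, Et2O, −78 to −20 °C; Et3N-deactivated silica
Reagents that add atoms: triethylsilyl trifluoromethanesulfonate, CC[Si](CC)(CC)OS(=O)(=O)C(F)(F)F
Why: In this soft enolisation (silyl dienol ether formation), O-silylation of the s-trans enal fixes the 1E bond, and allylic 1,3-strain in the Z-enal turns the benzoyloxy group outward while Et3N removes a C4 proton, so the new enol benzoate bond should be 3E.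

Step 4
Reactants: 5 1,3-dihydroxyacetone
Product: 6 3-hydroxy-2-oxopropyl benzoate
Conditions: BzCl (1 equiv), 5 (3 equiv), pyridine, CH2Cl2, 0 °C
Reagents that add atoms: benzoyl chloride, O=C(Cl)c1ccccc1
Why: This is a statistical O-acylation of a symmetric diol, where the excess of 5 is washed out with water and no stereocentre is involved.

Step 5
Reactants: 6 3-hydroxy-2-oxopropyl benzoate
Product: 8 (1Z)-2-(acetyloxy)-3-oxoprop-1-en-1-yl benzoate, via keto aldehyde 7 (not isolated)
Conditions: Dess–Martin periodinane (1.0 equiv), CH2Cl2, 0 °C; filtration through Celite; then Ac2O, Et3N, −20 °C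
Reagents that add atoms: acetic anhydride, CC(=O)OC(C)=O
Why: Dess–Martin oxidation of the ketol gives 7, whose acidic CH2 enolises to the conjugated enediol monoester, and O-acetylation (enol ester formation as with diosphenols) traps it with the benzoyloxy group anti to the formyl group for steric and dipole reasons, which is the Z isomer.

Step 6
Reactants: 4 (1E,3E)-4-[(triethylsilyl)oxy]buta-1,3-dien-1-yl benzoate; 8 (1Z)-2-(acetyloxy)-3-oxoprop-1-en-1-yl benzoate
Product: 9 (1S,2S,3R,6S)-1-acetoxy-2,3-bis(benzoyloxy)-6-(triethylsilyloxy)cyclohex-4-ene-1-carbaldehyde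
Conditions: (3aR)-1-(2-methylphenyl)-3,3-diphenyltetrahydro-1H,3H-pyrrolo[1,2-c][1,3,2]oxazaborole (20 mol%, from (R)-α,α-diphenylprolinol), (CF3SO2)2NH (17 mol%), 4 (1.5 equiv), CH2Cl2, −78 to −40 °C
Reagents that add atoms: none
Why: The boron cation binds the formyl oxygen of s-trans 8 syn to the formyl hydrogen and lowers the LUMO, and 4 adds in its s-cis form in a concerted but asynchronous normal-demand [4πs+2πs] cycloaddition in which C2–C3 forms ahead of C1–C6. The closest known reaction type is the oxazaborolidinium-catalysed enantioselective Diels–Alder reaction of 2-substituted acroleins, together with the known cycloadditions of 2-acyloxyacroleins and of (E,E)-1,4-diacyloxybutadienes. The single new ring, the six-membered carbocycle, is closed by an intermolecular suprafacial–suprafacial [4+2] cycloaddition that leaves the C4=C5 alkene between the two allylic C–O carbons. C3–O and C6–O become cis because both diene substituents are E (outside), C1–O and C2–O become cis because 8 is Z, the two pairs are linked by the endo position of the boron-bound formyl group (outside groups end cis to the endo group, so C7 lies on the face of C3–O and C6–O), and the absolute sense comes from the catalyst, whose phenyl group near boron covers the Re face of C1 so that the diene adds to the Si face. The step needs ortho regioselectivity, which is secured because OSiEt3 is a far stronger donor than OBz and puts the larger HOMO coefficient on the benzoyloxy-bearing terminus, which bonds to the electrophilic β-carbon C2. It also needs C=C over C=O chemoselectivity and survival of the silyl dienol ether, both helped by the low temperature and by keeping the imide substoichiometric to the oxazaborolidine so that no free strong acid is present.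

Step 7
Reactants: 9 (1S,2S,3R,6S)-1-acetoxy-2,3-bis(benzoyloxy)-6-(triethylsilyloxy)cyclohex-4-ene-1-carbaldehyde
Product: 12 (1R,2S,3R,6S)-1-(acetoxymethyl)-1,6-dihydroxycyclohex-4-ene-2,3-diyl dibenzoate, via primary alcohol 10 (not isolated), via rearranged silyl ether 11 (not isolated)
Conditions: NaBH4, THF–EtOH, −20 to 0 °C; then 1 M aq. HCl, 0 °C to rt
Reagents that add atoms: none
Why: Chemoselective borohydride reduction of the aldehyde beside the esters is followed by a base-promoted 1,2-O-to-O acyl migration through a five-membered orthoacid from the crowded tertiary oxygen to the primary one and then by acid hydrolysis of the triethylsilyl ether, and no stereocentre is touched because C1 carries no hydrogen and cannot epimerise or eliminate.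

Step 8
Reactants: 12 (1R,2S,3R,6S)-1-(acetoxymethyl)-1,6-dihydroxycyclohex-4-ene-2,3-diyl dibenzoate
Product: 13 (1R,2S,3R,6S)-6-acetoxy-1-(acetoxymethyl)-1-hydroxycyclohex-4-ene-2,3-diyl dibenzoate
Conditions: Ac2O, pyridine, 4-(dimethylamino)pyridine (5 mol%), CH2Cl2, 0 °C
Reagents that add atoms: acetic anhydride, CC(=O)OC(C)=O
Why: Nucleophile-catalysed acetylation takes the secondary allylic C6–OH (and any C7–OH left free) but not the tertiary C1–OH flanked by three substituted carbons, so every monoacetate isomer that step 7 could deliver should converge on 13.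

Compound list
1 | (Z)-but-2-ene-1,4-diol | OC/C=C\CO | starting material
2 | (2Z)-4-hydroxybut-2-en-1-yl benzoate | OC/C=C\COC(=O)c1ccccc1 | intermediate
3 | (2Z)-4-oxobut-2-en-1-yl benzoate | O=C/C=C\COC(=O)c1ccccc1 | intermediate
4 | (1E,3E)-4-[(triethylsilyl)oxy]buta-1,3-dien-1-yl benzoate | CC[Si](CC)(CC)O/C=C/C=C/OC(=O)c1ccccc1 | intermediate
5 | 1,3-dihydroxyacetone (sold as the dimer) | OCC(=O)CO | starting material
6 | 3-hydroxy-2-oxopropyl benzoate | OCC(=O)COC(=O)c1ccccc1 | intermediate
7 | 2,3-dioxopropyl benzoate (keto aldehyde, not isolated) | O=CC(=O)COC(=O)c1ccccc1 | intermediate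
8 | (1Z)-2-(acetyloxy)-3-oxoprop-1-en-1-yl benzoate | O=C/C(OC(C)=O)=C/OC(=O)c1ccccc1 | intermediate
9 | (1S,2S,3R,6S)-1-acetoxy-2,3-bis(benzoyloxy)-6-(triethylsilyloxy)cyclohex-4-ene-1-carbaldehyde | O=C[C@@]1(OC(C)=O)[C@@H](O[Si](CC)(CC)CC)C=C[C@@H](OC(=O)c2ccccc2)[C@@H]1OC(=O)c1ccccc1 | intermediate
10 | (1S,2S,3R,6S)-1-acetoxy-1-(hydroxymethyl)-6-(triethylsilyloxy)cyclohex-4-ene-2,3-diyl dibenzoate (primary alcohol, not isolated) | OC[C@@]1(OC(C)=O)[C@@H](O[Si](CC)(CC)CC)C=C[C@@H](OC(=O)c2ccccc2)[C@@H]1OC(=O)c1ccccc1 | intermediate
11 | (1S,2S,3R,6S)-1-(acetoxymethyl)-1-hydroxy-6-(triethylsilyloxy)cyclohex-4-ene-2,3-diyl dibenzoate (rearranged silyl ether, not isolated) | CC(=O)OC[C@@]1(O)[C@@H](O[Si](CC)(CC)CC)C=C[C@@H](OC(=O)c2ccccc2)[C@@H]1OC(=O)c1ccccc1 | intermediate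
12 | (1R,2S,3R,6S)-1-(acetoxymethyl)-1,6-dihydroxycyclohex-4-ene-2,3-diyl dibenzoate | CC(=O)OC[C@@]1(O)[C@@H](O)C=C[C@@H](OC(=O)c2ccccc2)[C@@H]1OC(=O)c1ccccc1 | intermediate
13 | (1R,2S,3R,6S)-6-acetoxy-1-(acetoxymethyl)-1-hydroxycyclohex-4-ene-2,3-diyl dibenzoate (CNP0196993.1) | CC(=O)OC[C@@]1(O)[C@@H](OC(C)=O)C=C[C@@H](OC(=O)c2ccccc2)[C@@H]1OC(=O)c1ccccc1 | target

Total step count: 8. Longest linear sequence: 6 steps (1, 2, 3, 6, 7, 8).

Steps most likely to fail

Step 6.
- **What may go wrong:** The trisubstituted, donor-bearing dienophile may react sluggishly. The diene may suffer protodesilylation or Mukaiyama-type side reactions at the cationic boron centre. Endo or facial selectivity may erode.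
- **Fallback:** Asymmetric catalysis is given up, and the antipodes are separated with an enzyme at the last alcohol stage. The fallback sets out from 4 and 8.
- Heating in toluene (90 °C, radical inhibitor) or pressing at 12 kbar in CH2Cl2 should give 9 together with the mirror-image adduct F1.
- The conditions of step 7 then carry the racemate through the mirror-image primary alcohol F2 and the mirror-image silyl ether F3 to 12 and the mirror-image diol F4.
- A triacylglycerol lipase (serine hydrolase class, for example from Burkholderia cepacia) with vinyl acetate in tert-butyl methyl ether follows. By the empirical size rule for secondary alcohols it should acetylate the (6R)-alcohol F4 to the mirror-image tetraester F5 and leave 12 untouched.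
- After chromatography the route is rejoined at 12.

Step 5.
- **What may go wrong:** The hypervalent iodine reagent may over-oxidise the enolised product. The keto aldehyde may hydrate or oligomerise. Acyl groups may exchange between the two enol oxygens, and Z selectivity may be incomplete.
- **Fallback:** Oxidation comes first, and the two enolic hydroxyls are then told apart by acidity. The fallback sets out from 5.
- Cu(OAc)2 in aqueous acetic acid oxidises the ketol, and the product is collected as its crystalline enediol tautomer, triose reductone F6.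
- The vinylogous-acid hydroxyl at C3 is benzoylated selectively as its mono-salt (1 equiv Et3N, BzCl, −20 °C) to give (1Z)-2-hydroxy-3-oxoprop-1-en-1-yl benzoate F7.
- AcCl with 2,6-lutidine then caps the remaining enol and the route is rejoined at 8.

Step 3.
- **What may go wrong:** Enal 3 may isomerise from Z to E before enolisation. By the same allylic-strain argument this would lead to a 3Z dienol ether that cannot reach the s-cis form. The product may also hydrolyse on purification.
- **Fallback:** Kinetic control is replaced by thermodynamic control and crystallisation. The fallback sets out from 3.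
- Benzoylation (BzCl, Et3N, 4-(dimethylamino)pyridine), followed in the same flask by equilibration with catalytic I2, should give crystalline (1E,3E)-buta-1,3-diene-1,4-diyl dibenzoate F8.
- MeLi (2 equiv, THF, −78 °C) cleaves one enol ester with retention of geometry to lithium (1E,3E)-4-(benzoyloxy)buta-1,3-dien-1-olate F9.
- Et3SiCl traps this enolate on oxygen and the route is rejoined at 4.

Further compounds
F1 | step 6 | (1R,2R,3S,6R)-1-acetoxy-2,3-bis(benzoyloxy)-6-(triethylsilyloxy)cyclohex-4-ene-1-carbaldehyde | O=C[C@]1(OC(C)=O)[C@H](O[Si](CC)(CC)CC)C=C[C@H](OC(=O)c2ccccc2)[C@H]1OC(=O)c1ccccc1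
F2 | step 6 | (1R,2R,3S,6R)-1-acetoxy-1-(hydroxymethyl)-6-(triethylsilyloxy)cyclohex-4-ene-2,3-diyl dibenzoate | OC[C@]1(OC(C)=O)[C@H](O[Si](CC)(CC)CC)C=C[C@H](OC(=O)c2ccccc2)[C@H]1OC(=O)c1ccccc1
F3 | step 6 | (1R,2R,3S,6R)-1-(acetoxymethyl)-1-hydroxy-6-(triethylsilyloxy)cyclohex-4-ene-2,3-diyl dibenzoate | CC(=O)OC[C@]1(O)[C@H](O[Si](CC)(CC)CC)C=C[C@H](OC(=O)c2ccccc2)[C@H]1OC(=O)c1ccccc1
F4 | step 6 | (1S,2R,3S,6R)-1-(acetoxymethyl)-1,6-dihydroxycyclohex-4-ene-2,3-diyl dibenzoate | CC(=O)OC[C@]1(O)[C@H](O)C=C[C@H](OC(=O)c2ccccc2)[C@H]1OC(=O)c1ccccc1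
F5 | step 6 | (1S,2R,3S,6R)-6-acetoxy-1-(acetoxymethyl)-1-hydroxycyclohex-4-ene-2,3-diyl dibenzoate | CC(=O)OC[C@]1(O)[C@H](OC(C)=O)C=C[C@H](OC(=O)c2ccccc2)[C@H]1OC(=O)c1ccccc1
F6 | step 5 | triose reductone, (2Z)-2,3-dihydroxyprop-2-enal | O=C/C(O)=C/O
F7 | step 5 | (1Z)-2-hydroxy-3-oxoprop-1-en-1-yl benzoate | O=C/C(O)=C/OC(=O)c1ccccc1
F8 | step 3 | (1E,3E)-buta-1,3-diene-1,4-diyl dibenzoate | O=C(O/C=C/C=C/OC(=O)c1ccccc1)c1ccccc1
F9 | step 3 | lithium (1E,3E)-4-(benzoyloxy)buta-1,3-dien-1-olate | [Li+].[O-]/C=C/C=C/OC(=O)c1ccccc1
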